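## Retrosynthetic overview

1. Ring E's enol ether is unveiled last from a C15 methyl acetal (lactol dehydration); the 3,19-diacetate comes from selective acetylation of a 3β,19,6β-triol.
2. Ring D (C9–O) is closed by oxa-Michael addition of the C13 alcohol of side-chain fragment 24 (C11–C16, C13 set by Sharpless epoxidation) onto an 8-en-7-one, itself made by 1,2-addition at C9 and oxidative transposition; 6β-OH comes from α-face reduction of a C6 ketone.
3. Ring A is built on ring B (from (R)-carvone) in one three-component cascade: methylmalonate (C3, C4, C18, C19) adds to the enone (C4–C5), the enolate adds to allyl acrylate (C1–C10), and Dieckmann closure forms C2–C3. The isopropenyl group relays chirality and is then excised to the C7=C8 enone.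
4. Enabling feature: quaternary C4 of ring A bears two oxidised carbons (C3–O and C19–O), so it is a latent methylmalonate; quaternary C10 lies α to oxygenated C9, so it is a latent ketone enolate; C1–C2 are bare methylenes, so they are an acrylate.
5. Ring order: B (chiral pool) → A (step 2) → E as its acetal in the fragment (step 14) → D (step 19) → E unsaturation (step 23).

Key step: step 2

Remark: position numbers follow labdane numbering of the target (carvone C1, C2, C3, C4, C5, C6 become C9, C10, C5, C6, C7, C8). Centres left open in a SMILES are epimer mixtures that converge later: C2 of 7; C8 of 7–13; C9 of 9, 10 and 26; C15 of 22–31; the peroxy carbon of 12.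

## Route

Step 1
Reactants: 1 (R)-(−)-carvone
Product: 2 trans-6-methylcarvone (5R,6S)
Conditions: LDA, THF, −78 °C; MeI, −78 → −20 °C
Reagents that add atoms: methyl iodide, CI
Why: Kinetic α′-deprotonation and alkylation of the cross-conjugated dienolate anti to the isopropenyl group installs C17 (enolate alkylation); this centre is erased in step 7, so its ratio is immaterial.

Step 2
Reactants: 2 trans-6-methylcarvone; 3 dimethyl 2-methylmalonate; 4 allyl acrylate
Product: 7 trans-decalin β-keto ester (ring A closed), via sodium enolate of the Michael adduct 5 (not isolated), via sodium ester enolate of the double Michael adduct 6 (not isolated)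
Conditions: 3, NaH, 15-crown-5, THF, 0 °C; 2, 0 °C → rt; then 4, −40 °C → rt; aq. NH4Cl
Reagents that add atoms: none
Why: Sodium methylmalonate adds 1,4 to the enone of 2 at C5, the resulting C9–C10 enolate 5 adds to allyl acrylate (C10–C1), and ester enolate 6 acylates one malonate ester (C2–C3) with loss of methoxide, the β-keto ester enolate being the thermodynamic sink. The closest known reaction type is the Michael–Michael–ring-closure (MIMIRC) sequence of enolates with acrylates, combined with conjugate addition–enolate trapping of carvone. Ring A closes by a 6-(enolexo)-exo-trig Dieckmann condensation through a chair. C5 is set by axial attack trans to the 7α-isopropenyl group, C10 by approach of the acrylate anti to the bulky new C5 substituent (trans ring fusion), and C4 by reversible choice between the diastereotopic esters, which should leave CO2CH3 rather than CH3 in the axial site 1,3 to the C10 methyl. The step needs C10-regiospecific enolate chemistry and no competing acceptor: the enolate arises only from the conjugate addition in an aprotic medium, 4 is added after 3 is consumed, and 2 has a single enone so no intramolecular double Michael path exists.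

Step 3
Reactants: 7 trans-decalin β-keto ester
Product: 8 3,9-diketo 19-methyl ester
Conditions: Pd(PPh3)4 (5 mol%), morpholine, THF, rt
Reagents that add atoms: none
Why: Tsuji-type deallylation by zerovalent palladium with morpholine as allyl acceptor, then spontaneous decarboxylation of the β-keto acid, removes the activating ester under neutral conditions that spare the C19 methyl ester.

Step 4
Reactants: 8 3,9-diketo 19-methyl ester
Product: 9 3β,9,19-triol
Conditions: LiAlH4, THF, 0 °C → rt; Rochelle salt work-up
Reagents that add atoms: none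
Why: Hydride reduction of ester and ketones; attack at C3 should come axially from the α face (β face screened by axial C19 and C20), giving the equatorial 3β-alcohol, while the C9 alcohol is re-oxidised in step 6.

Step 5
Reactants: 9 3β,9,19-triol
Product: 10 3,19-acetonide 9-alcohol
Conditions: 2,2-dimethoxypropane, PPTS, CH2Cl2, rt
Reagents that add atoms: 2,2-dimethoxypropane, COC(C)(C)OC
Why: The cis-disposed 3β-OH and axial 19-OH form the six-membered isopropylidene acetal (1,3-diol acetonide), leaving the hindered 9-OH free.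

Step 6
Reactants: 10 3,19-acetonide 9-alcohol
Product: 11 3,19-acetonide 9-ketone
Conditions: Dess–Martin periodinane, NaHCO3, CH2Cl2, rt
Reagents that add atoms: none
Why: Dess–Martin oxidation of the only free secondary alcohol restores the C9 ketone that activates C8–H for step 7.

Step 7
Reactants: 11 3,19-acetonide 9-ketone
Product: 14 Δ7-9-one acetonide, via methoxy hydroperoxide 12 (not isolated), via 7α-acetate 13 (not isolated)
Conditions: O3, CH2Cl2/MeOH, −78 °C; Ac2O, Et3N, DMAP, 0 °C → rt; then DBU, rt
Reagents that add atoms: none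
Why: Ozonolysis in methanol and acetylation trigger Criegee rearrangement (C7 migrates to oxygen with retention) to the 7α-acetate, and E1cB loss of acetate β to the C9 ketone gives the enone, erasing the relay centres C7 and C8.

Step 8
Reactants: 14 Δ7-9-one acetonide
Product: 15 7-ene-6,9-dione
Conditions: dirhodium tetrakis(caprolactamate) (1 mol%), t-BuOOH (70% aq.), 1,2-dichloroethane, 40 °C
Reagents that add atoms: tert-butyl hydroperoxide, CC(C)(C)OO
Why: Catalysed allylic oxidation of the only ring allylic methylene (C6, γ to the enone carbonyl) gives the ene-dione (enone γ-oxidation).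

Step 9
Reactants: 15 7-ene-6,9-dione
Product: 16 6β-hydroxy-7-en-9-one
Conditions: NaBH4 (1 equiv), CeCl3·7H2O, MeOH, −78 °C
Reagents that add atoms: none
Why: Luche 1,2-reduction should take the less hindered C6 carbonyl (C9 is flanked by quaternary C10 and C8–CH3), with hydride entering from the α face because the β face is blocked by the 1,3-diaxial C20 and C19, giving the axial 6β-alcohol.

Step 10
Reactants: 16 6β-hydroxy-7-en-9-one
Product: 17 6β-triethylsilyl ether
Conditions: TESOTf, 2,6-lutidine, CH2Cl2, −40 → 0 °C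
Reagents that add atoms: triethylsilyl trifluoromethanesulfonate, CC[Si](CC)(CC)OS(=O)(=O)C(F)(F)F
Why: Silyl triflate silylation protects the hindered axial alcohol for the organometallic and chromium steps.

Step 11
Reactants: 18 propargyl alcohol
Product: 19 2-methylidenepent-4-en-1-ol
Conditions: allylmagnesium bromide (2.5 equiv), CuI (5 mol%), Et2O, 0 °C → reflux; aq. NH4Cl
Reagents that add atoms: allylmagnesium bromide, C=CC[Mg]Br
Why: Alkoxide-directed allylmagnesiation of the propargylic alcohol followed by protonolysis gives the 2-allyl allylic alcohol (carbometalation).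

Step 12
Reactants: 19 2-methylidenepent-4-en-1-ol
Product: 20 (S)-2-allyl-2-(hydroxymethyl)oxirane
Conditions: Ti(OiPr)4 (10 mol%), L-(+)-diethyl tartrate (12 mol%), t-BuOOH, 4 Å MS, CH2Cl2, −20 °C
Reagents that add atoms: tert-butyl hydroperoxide, CC(C)(C)OO
Why: Sharpless asymmetric epoxidation epoxidises only the allylic-alcohol alkene, and the L-(+)-tartrate (the enantiomer that gives (S)-2-substituted glycidols) sets C13.

Step 13
Reactants: 20 (S)-2-allyl-2-(hydroxymethyl)oxirane
Product: 21 (R)-dithianylmethyl diol
Conditions: 1,3-dithiane, n-BuLi, THF, −30 °C; then 20 (pre-treated with n-BuLi, 1 equiv), −30 → 0 °C; aq. NH4Cl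
Reagents that add atoms: 1,3-dithiane, C1CSCCS1
Why: 2-Lithio-1,3-dithiane opens the 2,2-disubstituted epoxide at its CH2 terminus (SN2; the Payne-rearranged epoxide is the same compound), adding C15 as a masked aldehyde without touching C13.

Step 14
Reactants: 21 (R)-dithianylmethyl diol
Product: 22 (3R)-3-allyl-5-methoxyoxolan-3-ol
Conditions: PhI(O2CCF3)2, MeOH/CH2Cl2, 0 °C → rt; NaHCO3
Reagents that add atoms: methanol, CO
Why: Oxidative dethioacetalisation with the hypervalent iodine reagent unmasks the aldehyde, which is trapped by the primary hydroxyl and methanol as the five-membered cyclic methyl acetal.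

Step 15
Reactants: 22 (3R)-3-allyl-5-methoxyoxolan-3-ol
Product: 23 (3R)-3-(2-hydroxyethyl)-5-methoxyoxolan-3-ol
Conditions: O3, CH2Cl2/MeOH, −78 °C; then NaBH4, −78 °C → rt
Reagents that add atoms: ozone, [O-][O+]=O
Why: Ozonolysis of the terminal alkene with reductive work-up shortens the allyl arm to the C11 primary alcohol.

Step 16
Reactants: 23 (3R)-3-(2-hydroxyethyl)-5-methoxyoxolan-3-ol
Product: 24 (3S)-3-(2-iodoethyl)-5-methoxyoxolan-3-ol
Conditions: I2, PPh3, imidazole, CH2Cl2, 0 °C
Reagents that add atoms: iodine, II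
Why: Appel-type iodination converts only the primary alcohol; the tertiary alcohol is inert.

Step 17
Reactants: 17 6β-triethylsilyl ether; 24 (3S)-3-(2-iodoethyl)-5-methoxyoxolan-3-ol
Product: 26 C9 tertiary allylic alcohol, via dilithio reagent 25 (not isolated)
Conditions: 24, MeLi (1 equiv), then t-BuLi (2 equiv), Et2O, −78 °C; CeCl3, THF, −78 °C; 17, −78 → −20 °C; aq. NH4Cl
Reagents that add atoms: none
Why: Deprotonation, iodine–lithium exchange and transmetalation to cerium give a non-basic nucleophile that adds 1,2 to the hindered C9 enone carbonyl; the C9 configuration is erased in step 18.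

Step 18
Reactants: 26 C9 tertiary allylic alcohol
Product: 27 8-en-7-one with C9 side chain
Conditions: pyridinium chlorochromate, NaOAc, 4 Å MS, CH2Cl2, rt
Reagents that add atoms: pyridinium chlorochromate, [O-][Cr](=O)(=O)Cl.c1cc[nH+]cc1
Why: Babler–Dauben oxidative 1,3-transposition (chromate ester [3,3] shift, then oxidation) moves oxygen to C7; buffering preserves the silyl ether, acetonide and acetal.

Step 19
Reactants: 27 8-en-7-one with C9 side chain
Product: 28 9α,13-epoxy-7-ketone (spiro ether)
Conditions: KOt-Bu (0.2 equiv), THF, 0 °C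
Reagents that add atoms: none
Why: Base-catalysed intramolecular oxa-Michael addition (5-exo-trig) of the C13 alkoxide to C9 should occur axially on the α face, anti to C20, giving the 9α-O/9β-C11 spiro centre, with thermodynamic protonation placing the C8 methyl equatorial (8α); C13 is untouched.

Step 20
Reactants: 28 9α,13-epoxy-7-ketone (spiro ether)
Product: 29 3β,6β,19-triol 15-methyl acetal
Conditions: CSA (cat.), MeOH, rt
Reagents that add atoms: none
Why: Acid-catalysed methanolysis removes the isopropylidene acetal and the silyl ether, while the C15 methyl acetal only exchanges with the solvent.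

Step 21
Reactants: 29 3β,6β,19-triol 15-methyl acetal
Product: 30 3β,19-diacetate 15-methyl acetal
Conditions: Ac2O, pyridine, 0 °C → rt
Reagents that add atoms: acetic anhydride, CC(=O)OC(C)=O
Why: Acetylation should take the primary 19-OH and the equatorial 3β-OH, while the axial 6β-OH (1,3-diaxial to C19 and C20, α to the ketone) stays free without DMAP.

Step 22
Reactants: 30 3β,19-diacetate 15-methyl acetal
Product: 31 3β,19-diacetate 15-lactol
Conditions: AcOH/H2O/THF (2:1:1), 40 °C
Reagents that add atoms: water, O
Why: Mild aqueous acid hydrolyses the cyclic methyl acetal to the lactol without cleaving the acetates.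

Step 23
Reactants: 31 3β,19-diacetate 15-lactol
Product: 32 CNP0317137.1
Conditions: MsCl, Et3N, CH2Cl2, 0 → 40 °C
Reagents that add atoms: none
Why: Mesylation of the lactol hydroxyl and amine-induced elimination through the oxocarbenium ion (loss of H14) gives the 2,3-dihydrofuran under buffered, non-acidic conditions that avoid ionisation at C13.

## Compound list

1 | (R)-(−)-carvone, (5R)-2-methyl-5-(prop-1-en-2-yl)cyclohex-2-en-1-one | CC(=C)[C@@H]1CC=C(C)C(=O)C1 | starting material
2 | (5R,6S)-2,6-dimethyl-5-(prop-1-en-2-yl)cyclohex-2-en-1-one (trans-6-methylcarvone; minor 6-epimer converges) | CC(=C)[C@@H]1CC=C(C)C(=O)[C@H]1C | intermediate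
3 | dimethyl 2-methylmalonate | COC(=O)C(C)C(=O)OC | starting material
4 | allyl acrylate | C=CC(=O)OCC=C | starting material
5 | sodium enolate (O–C9=C10) of the C5 Michael adduct, malonate trans to isopropenyl | [Na+].[O-]C1=C(C)[C@H](C(C)(C(=O)OC)C(=O)OC)C[C@@H](C(C)=C)[C@@H]1C | intermediate
6 | sodium ester enolate of the double Michael adduct, C10 quaternary, propanoate chain trans to the malonate | [Na+].[O-]C(OCC=C)=CC[C@]1(C)C(=O)[C@@H](C)[C@H](C(C)=C)C[C@H]1C(C)(C(=O)OC)C(=O)OC | intermediate
7 | trans-decalin (5α-H, 10β-CH3): 3,9-dione, 2-CO2allyl, 4α-CH3, 4β-CO2CH3, 7α-isopropenyl, 8-CH3 | COC(=O)[C@@]1(C)C(=O)C(C(=O)OCC=C)C[C@@]2(C)[C@H]1C[C@@H](C(C)=C)C(C)C2=O | intermediate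
8 | as 7 without the C2 ester: 3,9-dione, 4α-CH3, 4β-CO2CH3, 7α-isopropenyl | COC(=O)[C@@]1(C)C(=O)CC[C@@]2(C)[C@H]1C[C@@H](C(C)=C)C(C)C2=O | intermediate
9 | 3β,9,19-triol, 4α-CH3, 7α-isopropenyl, 8-CH3, 10β-CH3, 5α-H | OC[C@@]1(C)[C@@H](O)CC[C@@]2(C)[C@H]1C[C@@H](C(C)=C)C(C)C2O | intermediate
10 | 3β,19-O-isopropylidene acetal of 9, free 9-OH | CC1(C)OC[C@@]2(C)[C@@H](O1)CC[C@@]3(C)[C@H]2C[C@@H](C(C)=C)C(C)C3O | intermediate
11 | 9-ketone of 10 | CC1(C)OC[C@@]2(C)[C@@H](O1)CC[C@@]3(C)[C@H]2C[C@@H](C(C)=C)C(C)C3=O | intermediate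
12 | 7α-(2-hydroperoxy-2-methoxypropan-2-yl) derivative from ozonolysis of 11 in methanol | CC1(C)OC[C@@]2(C)[C@@H](O1)CC[C@@]3(C)[C@H]2C[C@@H](C(C)(OC)OO)C(C)C3=O | intermediate
13 | 7α-acetoxy-9-ketone (Criegee product) | CC1(C)OC[C@@]2(C)[C@@H](O1)CC[C@@]3(C)[C@H]2C[C@@H](OC(C)=O)C(C)C3=O | intermediate
14 | 3β,19-(isopropylidenedioxy)-4α,8,10β-trimethyl-5α-decal-7-en-9-one | CC1(C)OC[C@@]2(C)[C@@H](O1)CC[C@@]3(C)[C@H]2CC=C(C)C3=O | intermediate
15 | corresponding 7-ene-6,9-dione | CC1(C)OC[C@@]2(C)[C@@H](O1)CC[C@@]3(C)[C@H]2C(=O)C=C(C)C3=O | intermediate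
16 | 6β-hydroxy-7-en-9-one | CC1(C)OC[C@@]2(C)[C@@H](O1)CC[C@@]3(C)[C@H]2[C@H](O)C=C(C)C3=O | intermediate
17 | 6β-triethylsilyl ether of 16 | CC1(C)OC[C@@]2(C)[C@@H](O1)CC[C@@]3(C)[C@H]2[C@H](O[Si](CC)(CC)CC)C=C(C)C3=O | intermediate
18 | propargyl alcohol (prop-2-yn-1-ol) | C#CCO | starting material
19 | 2-methylidenepent-4-en-1-ol | C=CCC(=C)CO | intermediate
20 | (S)-[2-(prop-2-en-1-yl)oxiran-2-yl]methanol | C=CC[C@]1(CO)CO1 | intermediate
21 | (R)-2-(1,3-dithian-2-ylmethyl)pent-4-ene-1,2-diol | C=CC[C@](O)(CO)CC1SCCCS1 | intermediate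
22 | (3R)-5-methoxy-3-(prop-2-en-1-yl)oxolan-3-ol (C5 anomers) | C=CC[C@]1(CC(OC)OC1)O | intermediate
23 | (3R)-3-(2-hydroxyethyl)-5-methoxyoxolan-3-ol | OCC[C@]1(CC(OC)OC1)O | intermediate
24 | (3S)-3-(2-iodoethyl)-5-methoxyoxolan-3-ol | ICC[C@]1(CC(OC)OC1)O | intermediate
25 | C,O-dilithio derivative of 24, used as its cerium reagent | [Li]CC[C@]1(CC(OC)OC1)O[Li] | intermediate
26 | tertiary allylic alcohol: C9(OH) carrying the C11–C16 chain, Δ7, 6β-OTES, 3,19-acetonide, (13R) free OH | CC1(C)OC[C@@]2(C)[C@@H](O1)CC[C@@]3(C)[C@H]2[C@H](O[Si](CC)(CC)CC)C=C(C)C3(O)CC[C@]4(CC(OC)OC4)O | intermediate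
27 | 8-en-7-one with the side chain on C9, 6β-OTES, 3,19-acetonide, (13R) free OH | CC1(C)OC[C@@]2(C)[C@@H](O1)CC[C@@]3(C)[C@H]2[C@H](O[Si](CC)(CC)CC)C(=O)C(C)=C3CC[C@]4(CC(OC)OC4)O | intermediate
28 | (13R)-15-methoxy-9α,13:15,16-diepoxy-6β-(triethylsilyloxy)-3β,19-(isopropylidenedioxy)labdan-7-one (8α-CH3) | CC1(C)OC[C@@]2(C)[C@@H](O1)CC[C@@]3(C)[C@H]2[C@H](O[Si](CC)(CC)CC)C(=O)[C@@H](C)[C@]35CC[C@]4(CC(OC)OC4)O5 | intermediate
29 | (13R)-3β,6β,19-trihydroxy-15-methoxy-9α,13:15,16-diepoxylabdan-7-one | OC[C@@]1(C)[C@@H](O)CC[C@@]2(C)[C@H]1[C@H](O)C(=O)[C@@H](C)[C@]23CC[C@]4(CC(OC)OC4)O3 | intermediate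
30 | (13R)-3β,19-diacetoxy-6β-hydroxy-15-methoxy-9α,13:15,16-diepoxylabdan-7-one | CC(=O)OC[C@@]1(C)[C@@H](OC(C)=O)CC[C@@]2(C)[C@H]1[C@H](O)C(=O)[C@@H](C)[C@]23CC[C@]4(CC(OC)OC4)O3 | intermediate
31 | (13R)-3β,19-diacetoxy-6β,15-dihydroxy-9α,13:15,16-diepoxylabdan-7-one (lactol) | CC(=O)OC[C@@]1(C)[C@@H](OC(C)=O)CC[C@@]2(C)[C@H]1[C@H](O)C(=O)[C@@H](C)[C@]23CC[C@]4(CC(O)OC4)O3 | intermediate
32 | CNP0317137.1, (13R)-3β,19-diacetoxy-6β-hydroxy-9α,13:15,16-diepoxylabd-14-en-7-one | CC(=O)OC[C@@]1(C)[C@@H](OC(C)=O)CC[C@@]2(C)[C@H]1[C@H](O)C(=O)[C@@H](C)[C@]21CC[C@]2(C=COC2)O1 | target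

## Step count and risks

Total steps: 23. Longest linear sequence: 17 (steps 1–10 and 17–23); steps 11–16 make fragment 24.

Step 2 (the cascade). The first conjugate addition may reverse, so that free malonate consumes the acrylate; proton transfer may move the enolate from C10 to C8; and the two malonate esters may be poorly discriminated. The fallback separates the events. It sets out from 2: a Mukaiyama–Michael addition of the trimethylsilyl ketene acetal of 3 (TBSOTf cat., CH2Cl2, −78 °C) should give the regiodefined C9 trimethylsilyl enol ether F1. MeLi then regenerates the C10 enolate, which is added to 4 at −78 °C and quenched to give the neutral keto triester F2. A separate Dieckmann closure (KOt-Bu, THF) returns to the route at 7.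

Step 19 (spiro-etherification). The oxa-Michael equilibrium may lie on the side of the open enone, or base may epimerise C6. The fallback sets out from 26 and avoids the conjugate addition: catalytic CSA at −20 °C should ionise the tertiary allylic alcohol, and the C13 hydroxyl captures the allyl cation at C9 from the α face to give the Δ7 spiro ether F3. Hydroboration–oxidation (BH3·SMe2, then NaBO3) places oxygen at C7 to give the 7-alcohol F4. Dess–Martin oxidation and brief DBU equilibration of C8 return to the route at 28.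

Step 9 (regioselective reduction). Discrimination between the C6 and C9 carbonyls may be insufficient, leading to over-reduction. The fallback sets out from 15 and reduces both carbonyls on purpose (excess NaBH4, CeCl3·7H2O, 0 °C) to the 6β,9-diol F5. MnO2 in CH2Cl2 should then re-oxidise only the unhindered allylic 9-OH, leaving the 1,3-diaxially shielded 6β-OH, and returns to the route at 16.

## Further compounds

F1 | step 2 | C9 trimethylsilyl enol ether of the C5 Michael adduct | C[Si](C)(C)OC1=C(C)[C@H](C(C)(C(=O)OC)C(=O)OC)C[C@@H](C(C)=C)[C@@H]1C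
F2 | step 2 | neutral keto triester (protonated form of 6) | C=CCOC(=O)CC[C@]1(C)C(=O)[C@@H](C)[C@H](C(C)=C)C[C@H]1C(C)(C(=O)OC)C(=O)OC
F3 | step 19 | Δ7 9α,13-spiro ether, 6β-OTES, 3,19-acetonide | CC1(C)OC[C@@]2(C)[C@@H](O1)CC[C@@]3(C)[C@H]2[C@H](O[Si](CC)(CC)CC)C=C(C)[C@]35CC[C@]4(CC(OC)OC4)O5
F4 | step 19 | 7-hydroxy 9α,13-spiro ether (C7 and C8 epimers) | CC1(C)OC[C@@]2(C)[C@@H](O1)CC[C@@]3(C)[C@H]2[C@H](O[Si](CC)(CC)CC)C(O)C(C)[C@]35CC[C@]4(CC(OC)OC4)O5
F5 | step 9 | 6β,9-dihydroxy-7-ene acetonide (C9 epimers) | CC1(C)OC[C@@]2(C)[C@@H](O1)CC[C@@]3(C)[C@H]2[C@H](O)C=C(C)C3O
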